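## Structural features

The target is (2S)-4′-O-geranylnaringenin, a chroman-4-one. Ring A (C4a–C8a, free hydroxyls on C5 and C7) is fused to the dihydropyranone ring C (O1–C2–C3–C4), and ring B, a para-disubstituted benzene whose 4′-oxygen carries an (E)-geranyl chain, sits on C2. C2 is the only stereocentre, so no relative stereochemistry has to be controlled. It is benzylic to a para-alkoxyphenyl group, bonded to O1 and β to the C4 ketone, so base opens ring C by retro-oxa-Michael reaction to the achiral 2′-hydroxychalcone and acid can ionise C2–O1; either erases the configuration. The geranyl aryl ether is the second fragile element: it is an allylic ether that acid cleaves or cyclises, and its two trisubstituted alkenes are open to boranes, electrophilic oxidants, hydrogen-atom donors and hydrogenation. The 5- and 7-hydroxyls make ring A very electron-rich and must be masked by groups that come off without acid or strong base. The real difficulty is therefore creating C2 in one absolute sense and carrying it, beside the geranyl alkenes, through ring closure and C4 oxygenation. The key step uses the fact that ring C with a C3=C4 alkene is a styrene of ring A whose C2 is an allylic aryl ether carbon: a vinyl group on C4a and a 1-arylallyl group on O1 are joined at C3=C4 by ring-closing metathesis, and the C4 ketone is the benzylic oxygenation product of that styrene.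

## Logic of the disconnections

**15 to 14.** The O–Si bonds on O5 and O7 are cut last. Silyl ethers are preferred to acetal protection because they leave with buffered fluoride, whereas an acetal needs acid that the allylic geranyl ether and the ionisable C2–O1 bond of 15 would not survive. The gain is a ring A that is inert to ylide, aryloxide, ruthenium, rhodium and hypervalent iodine reagents. The demand is that the fluoride step stays buffered so that no phenoxide or enolate opens ring C.

**14 to 13 to 11 (through 12).** The C4=O bond is traced to the C4–OH bond of 13, and that C4–O bond is cut to leave the C3=C4 alkene of 11. The oxygen is introduced after ring closure because an alkene is what metathesis delivers. A PdCl2/CuCl/O2 Wacker oxidation is not relied on: in ring-fused styrenes the nucleophile tends to enter at the carbon remote from the arene (C3 here), the allylic O1 pulls the other way, and the acidic medium endangers C2. Uncatalysed borane is excluded because it places boron at C3 and also attacks the geranyl alkenes. The demand is a hydrometalation that puts the heteroatom on benzylic C4 and ignores trisubstituted alkenes, followed by a neutral alcohol oxidation.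

**11 to 10.** The C3=C4 double bond is cut to give two terminal vinyl groups, one on C4a and one on C2. This removes ring C in a single operation and leaves an acyclic aryl allyl ether in which C2 is already set. The demand is that the catalyst reacts only with the two monosubstituted alkenes and that no acid, base, light or prolonged heat reaches the allylic, para-alkoxybenzylic C2–O1 bond. The descriptor stays (S) from 10 to 15 because the rank order O1 > ring B carbon > C3 > H holds in every compound.

**10 to 3 and 8 (through 9).** The O1–C2 bond is cut. This splits the molecule into a ring A phenol and a ring B cinnamyl electrophile of similar size, and it places the creation of the only stereocentre in a catalytic, branched-selective allylic substitution. The demand is high branched and facial selectivity with an ortho-substituted, electron-rich aryloxide, and suppression of re-ionisation of the electron-rich product.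

**3 to 2 to 1.** The exocyclic C=CH2 bond on C4a is cut to the formyl group of 2, and the two O–Si bonds are cut to reach 1. The aromatic ring with all three oxygens is bought, and the hydrogen-bonded ortho hydroxyl of 1 differentiates itself as the future O1. The demand is a methylenation that tolerates a free phenol and aryl silyl ethers.

**8 to 7 to 6 to 4 and 5.** The carbonate C–O bond is cut to the allylic alcohol 7, the alcohol is traced to the ester 6, and the O4′–C1″ bond is cut to 4 and 5. The (E)-cinnamyl geometry is bought with 4 and the geranyl geometry with 5. The demand is only that alkylation proceeds at the primary allylic carbon without allylic transposition, and that the leaving group of 8 releases a non-nucleophilic base.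

## Other disconnections considered

**Alternative 1:** The cut is C2–C3. Diazoketone A1 would be decomposed by Rh2(PTTL)4 (the enantiomer giving 2S), and the carbene at C3 would insert into one enantiotopic benzylic C2–H bond to give A2, which is identical with 14.
- In its favour: ring C, the stereocentre and the C4 ketone arrive together from an achiral precursor, so no later oxygenation is needed.
- Against it here: the ether oxygen lies five atoms from the carbene carbon, so formation of a five-membered oxonium ylide and [1,2]-shift of the para-alkoxybenzyl group to a 2-benzylbenzofuran-3-one is a serious competitor. The acceptor-only carbene can also cyclopropanate the nucleophilic geranyl alkenes or add to ring B, six-membered C–H insertion is less favoured than five-membered, and facial control with such carbenes is usually modest. Preparing A1 from a 2,6-disubstituted benzoic acid also needs a hazardous diazoalkane step.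
- Comparison: on step economy and redox economy Alternative 1 is the equal or the better of the chosen plan, since it reaches 14 directly. On mechanism the chosen plan is safer, because its ring-closing and stereo-defining steps each have one dominant pathway and the geranyl alkenes are spectators.

**Alternative 2:** The cuts are C2–C3 and O1–C8a, made before ring A exists. Aldehyde A3 and diene A4 would combine in a hetero-Diels–Alder reaction under (salen)CrCl or Ti(OiPr)4 with BINOL to give dihydropyranone A5 after acid work-up.
- In its favour: the cycloaddition is highly developed for aryl aldehydes, it sets C2 early, the C4 carbonyl is already present, and the geranyl alkenes are inert to it.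
- Against it here: ring A must then be built as a 5,7-dioxygenated benzene onto the enol ether carbons of A5. That needs several C–C bond formations and an aromatisation on a β-alkoxy enone that opens by β-elimination under the basic conditions such condensations require, which would destroy C2.
- Comparison: in expected enantiocontrol at C2, Alternative 2 is the equal or the better of the chosen plan. Structurally it discards a commercially available, fully oxygenated ring A and replaces it with a long de novo annulation, so it is clearly worse in step count and in risk after the key step.

**Alternative 3:** The cuts are C4a–C4, C4–C3 and O1–C2. Iodophenol A6 and alkyne A7 would undergo a carbonylative three-component coupling under PdCl2(PPh3)2 and a secondary amine to give flavone A8, and C2 would be set afterwards by asymmetric 1,4-reduction.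
- In its favour: three bonds form in one robust operation, A8 is achiral and stable, and no ionisable chiral ether has to be handled.
- Against it here: the stereocentre then depends on enantioselective hydride delivery to a β-aryl-β-alkoxy enone that is deactivated further by the 5,7-dialkoxy ring. Catalytic hydrogenation is excluded by the geranyl alkenes, and CuH–silane conjugate reduction is less established for 2-aryl chromones and risks over-reduction. The acetal protecting groups of A8 would also need acid that the geranyl ether does not tolerate, and A6 requires a regioselective iodination.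
- Comparison: in ring construction and convergence Alternative 3 is the equal or the better of the chosen plan, and its step count is similar or slightly lower. In control of C2 it is weaker, because the chosen plan sets C2 by a well-understood allylic substitution before the ring is closed.

Key step: step 7

**Remarks on the chemistry**
- L denotes O,O′-(1,1′-binaphthyl-2,2′-diyl) N,N-bis(1-phenylethyl)phosphoramidite. The (Sa,Sc,Sc) antipode is assumed to give the (S)-branched aryl ether, by analogy with the facial preference of this ligand family with aryl-substituted allyl carbonates. If the sense proved opposite, the (Ra,Rc,Rc) ligand would be used with no other change.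
- In step 2 the phenol is deprotonated by the first equivalent of ylide. This ionised form is treated as the same compound as 2 and 3 and carries no number, whereas the lithium aryloxide prepared in a separate operation in step 6 is numbered.

## Route

Step 1
Reactants: 1 2,4,6-trihydroxybenzaldehyde
Product: 2 4,6-bis(tert-butyldimethylsilyloxy)-2-hydroxybenzaldehyde
Conditions: TBSCl (2.1 equiv), imidazole (2.5 equiv), CH2Cl2–DMF, 0 °C
Reagents that add atoms: tert-butyldimethylsilyl chloride, CC(C)(C)[Si](C)(C)Cl
Why: Silylation of phenols; the hydroxyl that stays free is the one held in the hydrogen bond to the formyl oxygen, and because the two ortho hydroxyls are equivalent the bis-ether is a single regioisomer; the stoichiometry stops the reaction before the third, least reactive hydroxyl.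

Step 2
Reactants: 2 4,6-bis(tert-butyldimethylsilyloxy)-2-hydroxybenzaldehyde
Product: 3 3,5-bis(tert-butyldimethylsilyloxy)-2-vinylphenol
Conditions: Ph3PCH3Br (2.5 equiv), NaN(SiMe3)2 (2.4 equiv), THF, 0 °C → rt; pH 7 buffer work-up
Reagents that add atoms: methyltriphenylphosphonium bromide, C[P+](c1ccccc1)(c1ccccc1)c1ccccc1.[Br-]
Why: Wittig methylenation, a known way from salicylaldehydes to 2-vinylphenols; the first equivalent of ylide deprotonates the phenol and the second olefinates the aldehyde; the non-nucleophilic amide base spares the aryl silyl ethers, and the electron-rich vinylphenol is kept from acid and used promptly.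

Step 3
Reactants: 4 methyl (E)-3-(4-hydroxyphenyl)acrylate; 5 geranyl bromide
Product: 6 methyl (E)-3-[4-(geranyloxy)phenyl]acrylate
Conditions: K2CO3, DMF, rt
Reagents that add atoms: none
Why: Williamson ether synthesis; the phenoxide displaces bromide by SN2 at the primary allylic carbon, so the (E)-geranyl geometry is retained and O-alkylation is favoured in the polar aprotic medium.

Step 4
Reactants: 6 methyl (E)-3-[4-(geranyloxy)phenyl]acrylate
Product: 7 (E)-3-[4-(geranyloxy)phenyl]prop-2-en-1-ol
Conditions: iBu2AlH (2.3 equiv), CH2Cl2, −78 → 0 °C; aq. KNaC4H4O6 (potassium sodium tartrate)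
Reagents that add atoms: none
Why: 1,2-Reduction of an α,β-unsaturated ester to the allylic alcohol by iBu2AlH; the alkene geometry, the aryl ether and the geranyl alkenes are untouched.

Step 5
Reactants: 7 (E)-3-[4-(geranyloxy)phenyl]prop-2-en-1-ol
Product: 8 tert-butyl (E)-3-[4-(geranyloxy)phenyl]allyl carbonate
Conditions: Boc2O (1.3 equiv), DMAP (10 mol %), CH2Cl2, 0 °C → rt
Reagents that add atoms: di-tert-butyl dicarbonate, CC(C)(C)OC(=O)OC(=O)OC(C)(C)C
Why: DMAP-catalysed O-acylation of a primary allylic alcohol; the tert-butyl carbonate is chosen because its later ionisation releases CO2 and bulky tert-butoxide, which neither attacks aryl silyl ethers nor competes as a nucleophile the way methoxide could.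

Step 6
Reactants: 3 3,5-bis(tert-butyldimethylsilyloxy)-2-vinylphenol; 8 tert-butyl (E)-3-[4-(geranyloxy)phenyl]allyl carbonate
Product: 10 (S)-1-{1-[4-(geranyloxy)phenyl]allyloxy}-3,5-bis(tert-butyldimethylsilyloxy)-2-vinylbenzene, via lithium aryloxide 9 (not isolated)
Conditions: 3 (1.3 equiv), LiN(SiMe3)2 (1.3 equiv), THF, 0 °C; then 8, [Ir(cod)Cl]2 (2 mol %), (Sa,Sc,Sc)-L (4 mol %, preactivated with n-PrNH2), THF, rt, dark
Reagents that add atoms: none
Why: Iridium-catalysed enantioselective branched allylic etherification of an aryloxide; the cyclometalated iridium–phosphoramidite ionises the carbonate to an (η3-allyl)Ir intermediate and the aryloxide attacks the aryl-bearing terminus on the face opposite the metal, the ligand configuration fixing (S) at C2; lithium in THF favours O- over C-allylation, the geranyl aryl ether is too poor a leaving group on too substituted an allyl unit to ionise, and the reaction is stopped at full conversion to limit re-ionisation of the product.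

Step 7
Reactants: 10 (S)-1-{1-[4-(geranyloxy)phenyl]allyloxy}-3,5-bis(tert-butyldimethylsilyloxy)-2-vinylbenzene
Product: 11 (S)-2-[4-(geranyloxy)phenyl]-5,7-bis(tert-butyldimethylsilyloxy)-2H-chromene
Conditions: first-generation Grubbs catalyst Cl2(PCy3)2Ru=CHPh (5 mol %), CH2Cl2 (0.01 M), 40 °C, Ar, dark; then ethyl vinyl ether
Reagents that add atoms: none
Why: Ring-closing olefin metathesis of a styrene–allyl ether diene, the established route from 2-vinylaryl allyl ethers to 2H-chromenes. The benzylidene exchanges with one monosubstituted alkene to give a new Ru=CHR alkylidene, intramolecular [2+2] cycloaddition with the second vinyl group gives a ruthenacyclobutane, and its cycloreversion forms C3=C4 and releases Ru=CH2, which carries the chain and expels ethylene. Ring C closes as a six-membered ring by joining the two internal vinyl carbons (C3 from the allyl unit on C2, C4 from the vinyl on C4a) so that the new alkene lies inside the ring, the aryl ether O1–C8a acting as a rigid cis tether; loss of gaseous ethylene makes the closure irreversible. No stereocentre is formed, and C2 is not a reacting atom, so its configuration is carried over unchanged as long as acid, light and prolonged heat are excluded and neither ionisation of C2–O1 nor electrocyclic opening of the 2H-chromene intervenes. The selectivity required is for the two monosubstituted alkenes over the two trisubstituted geranyl alkenes; it is secured by the substitution pattern, since the phosphine-only first-generation catalyst does not readily engage trisubstituted alkenes, and by the intramolecular productive pathway at high dilution. Migration of the allyl double bond induced by Ru–H species, which would destroy C2, is limited by a short reaction time and by quenching with ethyl vinyl ether before concentration.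

Step 8
Reactants: 11 (S)-2-[4-(geranyloxy)phenyl]-5,7-bis(tert-butyldimethylsilyloxy)-2H-chromene
Product: 13 (2S)-2-[4-(geranyloxy)phenyl]-5,7-bis(tert-butyldimethylsilyloxy)chroman-4-ol (mixture of C4 epimers), via C4 catechol boronate 12 (not isolated)
Conditions: catecholborane (2 equiv), [Rh(cod)2]BF4 (3 mol %), rac-1-(2-diphenylphosphino-1-naphthyl)isoquinoline (3 mol %), THF, 0 °C → rt; then NaBO3·4H2O, THF–H2O, 0 °C → rt
Reagents that add atoms: sodium perborate, [Na+].[Na+].O[B-]1(O)OO[B-](O)(O)OO1 (the C4 oxygen); catecholborane, [H]B1Oc2ccccc2O1 (the boron of 12 and the new C3 hydrogen)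
Why: Rhodium-catalysed hydroboration of a ring-fused vinylarene; Rh–H adds so that rhodium sits on benzylic C4 as an η3-benzyl stabilised by ring A, giving boronate 12, whereas uncatalysed borane would put boron on C3 and attack the geranyl alkenes; the trisubstituted geranyl alkenes are inert to catecholborane under these conditions, perborate converts C–B into C–OH with retention at mild pH, and the C4 configuration is irrelevant because C4 is oxidised next.

Step 9
Reactants: 13 (2S)-2-[4-(geranyloxy)phenyl]-5,7-bis(tert-butyldimethylsilyloxy)chroman-4-ol
Product: 14 (S)-2-[4-(geranyloxy)phenyl]-5,7-bis(tert-butyldimethylsilyloxy)chroman-4-one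
Conditions: Dess–Martin periodinane (1.3 equiv), NaHCO3, CH2Cl2, 0 °C → rt
Reagents that add atoms: none
Why: Dess–Martin oxidation of a secondary benzylic alcohol to the aryl ketone in a buffered medium that is neither acidic nor basic, so neither ionisation at C4 nor ring opening at C2–O1 is expected; alkenes and silyl ethers are inert to the reagent.

Step 10
Reactants: 14 (S)-2-[4-(geranyloxy)phenyl]-5,7-bis(tert-butyldimethylsilyloxy)chroman-4-one
Product: 15 (S)-2-[4-(geranyloxy)phenyl]-5,7-dihydroxychroman-4-one (target, CNP0123225.1)
Conditions: Bu4NF (2.2 equiv), AcOH (2.5 equiv), THF, 0 °C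
Reagents that add atoms: none
Why: Fluoride cleavage of aryl silyl ethers; both departing phenoxides are conjugated with the C4 ketone, so cleavage should be fast at 0 °C, and acetic acid keeps the medium buffered so that no phenoxide or enolate opens ring C to the chalcone, which would racemise C2; the geranyl ether is inert to fluoride.

## Compound list

1 | 2,4,6-trihydroxybenzaldehyde | O=Cc1c(O)cc(O)cc1O | starting material
2 | 4,6-bis(tert-butyldimethylsilyloxy)-2-hydroxybenzaldehyde | O=Cc1c(O)cc(O[Si](C)(C)C(C)(C)C)cc1O[Si](C)(C)C(C)(C)C | intermediate
3 | 3,5-bis(tert-butyldimethylsilyloxy)-2-vinylphenol | C=Cc1c(O)cc(O[Si](C)(C)C(C)(C)C)cc1O[Si](C)(C)C(C)(C)C | intermediate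
4 | methyl (E)-3-(4-hydroxyphenyl)acrylate | COC(=O)/C=C/c1ccc(O)cc1 | starting material
5 | geranyl bromide, (E)-1-bromo-3,7-dimethylocta-2,6-diene | CC(C)=CCC/C(C)=C/CBr | starting material
6 | methyl (E)-3-[4-(geranyloxy)phenyl]acrylate | COC(=O)/C=C/c1ccc(OC/C=C(\C)CCC=C(C)C)cc1 | intermediate
7 | (E)-3-[4-(geranyloxy)phenyl]prop-2-en-1-ol | OC/C=C/c1ccc(OC/C=C(\C)CCC=C(C)C)cc1 | intermediate
8 | tert-butyl (E)-3-[4-(geranyloxy)phenyl]allyl carbonate | CC(C)(C)OC(=O)OC/C=C/c1ccc(OC/C=C(\C)CCC=C(C)C)cc1 | intermediate
9 | lithium 3,5-bis(tert-butyldimethylsilyloxy)-2-vinylphenoxide | [Li+].C=Cc1c([O-])cc(O[Si](C)(C)C(C)(C)C)cc1O[Si](C)(C)C(C)(C)C | intermediate (not isolated)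
10 | (S)-1-{1-[4-(geranyloxy)phenyl]allyloxy}-3,5-bis(tert-butyldimethylsilyloxy)-2-vinylbenzene | C=C[C@H](Oc1cc(O[Si](C)(C)C(C)(C)C)cc(O[Si](C)(C)C(C)(C)C)c1C=C)c1ccc(OC/C=C(\C)CCC=C(C)C)cc1 | intermediate
11 | (S)-2-[4-(geranyloxy)phenyl]-5,7-bis(tert-butyldimethylsilyloxy)-2H-chromene | CC(C)(C)[Si](C)(C)Oc1cc(O[Si](C)(C)C(C)(C)C)c2C=C[C@@H](c3ccc(OC/C=C(\C)CCC=C(C)C)cc3)Oc2c1 | intermediate
12 | 2-{(2S)-2-[4-(geranyloxy)phenyl]-5,7-bis(tert-butyldimethylsilyloxy)chroman-4-yl}-1,3,2-benzodioxaborole (C4 epimers) | CC(C)(C)[Si](C)(C)Oc1cc(O[Si](C)(C)C(C)(C)C)c2C(B4Oc5ccccc5O4)C[C@@H](c3ccc(OC/C=C(\C)CCC=C(C)C)cc3)Oc2c1 | intermediate (not isolated)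
13 | (2S)-2-[4-(geranyloxy)phenyl]-5,7-bis(tert-butyldimethylsilyloxy)chroman-4-ol (C4 epimers) | CC(C)(C)[Si](C)(C)Oc1cc(O[Si](C)(C)C(C)(C)C)c2C(O)C[C@@H](c3ccc(OC/C=C(\C)CCC=C(C)C)cc3)Oc2c1 | intermediate
14 | (S)-2-[4-(geranyloxy)phenyl]-5,7-bis(tert-butyldimethylsilyloxy)chroman-4-one | CC(C)(C)[Si](C)(C)Oc1cc(O[Si](C)(C)C(C)(C)C)c2C(=O)C[C@@H](c3ccc(OC/C=C(\C)CCC=C(C)C)cc3)Oc2c1 | intermediate
15 | (S)-2-[4-(geranyloxy)phenyl]-5,7-dihydroxychroman-4-one | CC(C)=CCC/C(C)=C/COc1ccc([C@@H]2CC(=O)c3c(O)cc(O)cc3O2)cc1 | target

## Step count and least certain steps

Total step count: 10. Longest linear sequence: 8 steps (4 → 6 → 7 → 8 → 10 → 11 → 13 → 14 → 15, steps 3 to 10). The ring A branch (steps 1 and 2) joins at step 6.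

**Step 7 (key step).** The most likely failure is slow closure at the di-ortho-substituted, electron-rich styrene, so that the catalyst decays before turnover. Ru–H species formed on decay could then shift the allyl double bond into conjugation with O1 and erase C2, and light or heat could racemise the product by reversible six-electron ring opening of the 2H-chromene. The second-generation catalyst Cl2(PCy3)(H2IMes)Ru=CHPh would be the first adjustment, but that is only a change of conditions and it raises the risk at the geranyl alkenes. The fallback closes ring C without metathesis. It sets out from 7 and 2. Alcohol 7 would be oxidised with MnO2 in CH2Cl2 to (E)-3-[4-(geranyloxy)phenyl]acrylaldehyde F1. Aldehyde 2 and F1 would then be combined under a diarylprolinol silyl ether (the antipode that places ring B as in 11) with a benzoic acid co-catalyst in toluene. Iminium activation allows conjugate addition of the phenol oxygen to the future C2, and the resulting enamine undergoes aldol condensation with the ring A formyl group. The product would be (R)-2-[4-(geranyloxy)phenyl]-5,7-bis(tert-butyldimethylsilyloxy)-2H-chromene-3-carbaldehyde F2; the descriptor differs from that of 11 only because the formyl group raises the rank of C3. Decarbonylation of F2 with stoichiometric RhCl(PPh3)3 in toluene at the lowest workable temperature would return to the route at 11. The weak points of this detour are the hindered, deactivated aldehyde of 2 in the aldol step and thermal stress on C2 during decarbonylation.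

**Step 6.** The likely failures are erosion of branched and facial selectivity through reversible ionisation of the para-alkoxy-activated product, which would leak to the linear cinnamyl ether and to the racemate; sluggish attack by the ortho-substituted aryloxide; and competing C-allylation of the phloroglucinol-type ring. The fallback takes C2 from an epoxidation and an SN2 opening instead of a metal–allyl intermediate. It sets out from 7 and 3. Sharpless asymmetric epoxidation of 7 (Ti(OiPr)4, L-(+)-diisopropyl tartrate, t-BuOOH, 4 Å molecular sieves, CH2Cl2, −20 °C) would give ((2S,3S)-3-[4-(geranyloxy)phenyl]oxiran-2-yl)methanol F3; the geranyl alkenes are not allylic alcohols and are left alone. Ti(OiPr)4-assisted opening of F3 at the benzylic carbon by phenol 3, with inversion, would give (2S,3R)-3-[3,5-bis(tert-butyldimethylsilyloxy)-2-vinylphenoxy]-3-[4-(geranyloxy)phenyl]propane-1,2-diol F4. 1,1′-Thiocarbonyldiimidazole would convert F4 into (S)-4-{(R)-[3,5-bis(tert-butyldimethylsilyloxy)-2-vinylphenoxy][4-(geranyloxy)phenyl]methyl}-1,3-dioxolane-2-thione F5. Corey–Winter olefination of F5 with 1,3-dimethyl-2-phenyl-1,3,2-diazaphospholidine at 40 °C would give the terminal alkene and return to the route at 10. The weak point is the acid lability of the electron-rich epoxy alcohol, which would have to be used crude.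

**Step 8.** The likely failures are delivery of boron to C3 instead of C4 under crowding by the C5 silyloxy group, Rh–H-induced migration of the double bond towards C2 (which would forfeit the stereocentre in that fraction), and partial loss of an aryl silyl ether during the perborate oxidation. The fallback replaces hydrometalation by a radical Markovnikov hydration (Mukaiyama hydration). It sets out from 11: with Mn(dpm)3 (catalytic), PhSiH3 and O2 in i-PrOH–CH2Cl2 at 0 °C, a hydrogen atom is transferred to C3, the C4 benzylic radical stabilised by ring A is trapped by oxygen, and reduction of the peroxide gives the alcohol, returning to the route at 13 (any ketone formed is already 14). No new compound is involved. The weak point is that the trisubstituted geranyl alkenes are also hydrogen-atom acceptors, so the reaction would have to be stopped at partial conversion.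

**Step 2.** The likely failures are incomplete olefination of the deactivated phenoxide aldehyde, silyl transfer between aryl silyl ether and phenoxide, and acid-induced oligomerisation of the very electron-rich vinylphenol on isolation. The fallback changes the order of events so that no free vinylphenol is handled. It sets out from 2 and 8: the lithium salt of 2 would be allylated under the conditions of step 6 to give (S)-2-{1-[4-(geranyloxy)phenyl]allyloxy}-4,6-bis(tert-butyldimethylsilyloxy)benzaldehyde F6, and the now neutral and more electrophilic aldehyde of F6 would be methylenated with Ph3P=CH2 in THF at 0 °C, returning to the route at 10. The weak point is that the formyl-stabilised aryloxide is a poorer nucleophile and a better leaving group, so the etherification would be slower and the product more prone to re-ionisation.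

## Further compounds

F1 | step 7 | (E)-3-[4-(geranyloxy)phenyl]acrylaldehyde | O=C/C=C/c1ccc(OC/C=C(\C)CCC=C(C)C)cc1
F2 | step 7 | (R)-2-[4-(geranyloxy)phenyl]-5,7-bis(tert-butyldimethylsilyloxy)-2H-chromene-3-carbaldehyde | CC(C)(C)[Si](C)(C)Oc1cc(O[Si](C)(C)C(C)(C)C)c2C=C(C=O)[C@@H](c3ccc(OC/C=C(\C)CCC=C(C)C)cc3)Oc2c1
F3 | step 6 | ((2S,3S)-3-[4-(geranyloxy)phenyl]oxiran-2-yl)methanol | OC[C@@H]1O[C@H]1c1ccc(OC/C=C(\C)CCC=C(C)C)cc1
F4 | step 6 | (2S,3R)-3-[3,5-bis(tert-butyldimethylsilyloxy)-2-vinylphenoxy]-3-[4-(geranyloxy)phenyl]propane-1,2-diol | OC[C@H](O)[C@H](Oc1cc(O[Si](C)(C)C(C)(C)C)cc(O[Si](C)(C)C(C)(C)C)c1C=C)c1ccc(OC/C=C(\C)CCC=C(C)C)cc1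
F5 | step 6 | (S)-4-{(R)-[3,5-bis(tert-butyldimethylsilyloxy)-2-vinylphenoxy][4-(geranyloxy)phenyl]methyl}-1,3-dioxolane-2-thione | S=C1OC[C@H](O1)[C@H](Oc2cc(O[Si](C)(C)C(C)(C)C)cc(O[Si](C)(C)C(C)(C)C)c2C=C)c2ccc(OC/C=C(\C)CCC=C(C)C)cc2
F0 | step 8 | none | none
F6 | step 2 | (S)-2-{1-[4-(geranyloxy)phenyl]allyloxy}-4,6-bis(tert-butyldimethylsilyloxy)benzaldehyde | C=C[C@H](Oc1cc(O[Si](C)(C)C(C)(C)C)cc(O[Si](C)(C)C(C)(C)C)c1C=O)c1ccc(OC/C=C(\C)CCC=C(C)C)cc1
A1 | alternative 1 | 2-diazo-1-{2-[4-(geranyloxy)benzyloxy]-4,6-bis(tert-butyldimethylsilyloxy)phenyl}ethan-1-one | [N-]=[N+]=CC(=O)c1c(OCc2ccc(OC/C=C(\C)CCC=C(C)C)cc2)cc(O[Si](C)(C)C(C)(C)C)cc1O[Si](C)(C)C(C)(C)C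
A2 | alternative 1 | (S)-2-[4-(geranyloxy)phenyl]-5,7-bis(tert-butyldimethylsilyloxy)chroman-4-one | CC(C)(C)[Si](C)(C)Oc1cc(O[Si](C)(C)C(C)(C)C)c2C(=O)C[C@@H](c3ccc(OC/C=C(\C)CCC=C(C)C)cc3)Oc2c1
A3 | alternative 2 | 4-(geranyloxy)benzaldehyde | O=Cc1ccc(OC/C=C(\C)CCC=C(C)C)cc1
A4 | alternative 2 | (E)-1-methoxy-3-(trimethylsilyloxy)buta-1,3-diene | CO/C=C/C(=C)O[Si](C)(C)C
A5 | alternative 2 | (S)-2-[4-(geranyloxy)phenyl]-2,3-dihydro-4H-pyran-4-one | O=C1C[C@@H](c2ccc(OC/C=C(\C)CCC=C(C)C)cc2)OC=C1
A6 | alternative 3 | 2-iodo-3,5-bis(methoxymethoxy)phenol | COCOc1cc(O)c(I)c(OCOC)c1
A7 | alternative 3 | 1-ethynyl-4-(geranyloxy)benzene | C#Cc1ccc(OC/C=C(\C)CCC=C(C)C)cc1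
A8 | alternative 3 | 2-[4-(geranyloxy)phenyl]-5,7-bis(methoxymethoxy)-4H-chromen-4-one | COCOc1cc(OCOC)c2c(=O)cc(-c3ccc(OC/C=C(\C)CCC=C(C)C)cc3)oc2c1
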